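**Retrosynthetic overview**
- The strategy rests on ring B. Its carbons C1'–C6' carry oxygen on C2', C4' and C6', the acetyl group on C5', the methyl on C3' and the bridge on C1'. This is a folded tetraketide, so ring B is opened at C4'–C5' to the 3,5,7-triketo ester 15 (chain C1 = C4', C2 = C3', C3 = C2', C4 = C1', C5 = C6', C6 = C5', C7/C8 = acetyl).
- 15 comes from its C7 dioxolane 14. The bridge bond (ArCH2–C4) is made by C-alkylation of the ketal-masked diketo ester 13 with the ring A benzylic bromide 8, after all strong-base chemistry on the chain is finished. 13 comes from the dianion of methyl 2-methyl-3-oxobutanoate and the ketal-masked acetoacetyl Weinreb amide 10.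
- Ring A is bought aromatic as 2,4,6-trimethoxytoluene. Butanoylation, ketone-directed cleavage of the two ortho methyl ethers (which fixes the one oxygen that keeps its methyl), formylation of the last free carbon, benzylation, reduction and bromination give 8.
- Ring order: ring A is present from the start, ring B is closed in step 11, and hydrogenolysis of the two benzyl ethers ends the route.

Key step: step 11

Assumption: the target has no stereocentre. The chain stereocentres of 13–16 (C2, C4) vanish when ring B aromatises, so these compounds are carried as mixtures of stereoisomers and keto–enol forms. Ethyl 2-(2-methyl-1,3-dioxolan-2-yl)acetate is taken as a purchasable compound.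

**Route**

Step 1
Reactants: 1 1,3,5-trimethoxy-2-methylbenzene; 2 butanoyl chloride
Product: 3 1-(2,4,6-trimethoxy-3-methylphenyl)butan-1-one
Conditions: AlCl3 (1.1 equiv), CH2Cl2, 0 °C; then ice/1 M HCl
Reagents that add atoms: none
Why: Friedel–Crafts acylation at one of the two equivalent free positions of a trialkoxyarene, so only one regioisomer can form and the new ketone deactivates the ring against a second acylation.

Step 2
Reactants: 3 1-(2,4,6-trimethoxy-3-methylphenyl)butan-1-one
Product: 4 1-(2,6-dihydroxy-4-methoxy-3-methylphenyl)butan-1-one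
Conditions: BCl3 (3.5 equiv), CH2Cl2, −78 °C → rt; then H2O
Reagents that add atoms: none
Why: Chelation-directed ether cleavage by BCl3 should remove only the two methoxy groups ortho to the ketone (one of them also sterically activated between acyl and methyl), while the para methoxy group cannot chelate and stays as the OMe of ring A.

Step 3
Reactants: 4 1-(2,6-dihydroxy-4-methoxy-3-methylphenyl)butan-1-one
Product: 5 3-butanoyl-2,4-dihydroxy-6-methoxy-5-methylbenzaldehyde
Conditions: Cl2CHOMe, TiCl4 (3.5 equiv), CH2Cl2, 0 °C; then 1 M HCl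
Reagents that add atoms: dichloromethyl methyl ether COC(Cl)Cl; water O
Why: Rieche formylation at the only unsubstituted ring carbon, which is ortho or para to all three oxygen donors, and without the chromone formation that a Vilsmeier reagent can cause at an ortho-hydroxyaryl alkyl ketone.

Step 4
Reactants: 5 3-butanoyl-2,4-dihydroxy-6-methoxy-5-methylbenzaldehyde
Product: 6 2,4-bis(benzyloxy)-3-butanoyl-6-methoxy-5-methylbenzaldehyde
Conditions: BnBr (2.5 equiv), K2CO3, DMF, 60 °C
Reagents that add atoms: benzyl bromide BrCc1ccccc1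
Why: Williamson etherification in a polar aprotic solvent, warm enough to alkylate the two hydrogen-bonded phenols; O-alkylation is the only path that keeps the fully substituted ring aromatic.

Step 5
Reactants: 6 2,4-bis(benzyloxy)-3-butanoyl-6-methoxy-5-methylbenzaldehyde
Product: 7 1-[2,6-bis(benzyloxy)-3-(hydroxymethyl)-4-methoxy-5-methylphenyl]butan-1-one
Conditions: NaBH4 (1 equiv), THF/MeOH, 0 °C
Reagents that add atoms: none
Why: Chemoselective borohydride reduction of the aldehyde; the butanoyl ketone is twisted out of the ring plane between two ortho benzyloxy groups and should react much more slowly.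

Step 6
Reactants: 7 1-[2,6-bis(benzyloxy)-3-(hydroxymethyl)-4-methoxy-5-methylphenyl]butan-1-one
Product: 8 1-[2,6-bis(benzyloxy)-3-(bromomethyl)-4-methoxy-5-methylphenyl]butan-1-one
Conditions: PBr3 (0.4 equiv), Et2O, 0 °C; cold NaHCO3 wash, crude used at once
Reagents that add atoms: phosphorus tribromide BrP(Br)Br
Why: Benzylic alcohol to bromide through the phosphite ester; the hexasubstituted ring has no free carbon for Friedel–Crafts self-alkylation, so the electron-rich bromide should survive a cold work-up.

Step 7
Reactants: 9 ethyl 2-(2-methyl-1,3-dioxolan-2-yl)acetate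
Product: 10 N-methoxy-N-methyl-2-(2-methyl-1,3-dioxolan-2-yl)acetamide
Conditions: MeNH(OMe)·HCl (1.5 equiv), i-PrMgCl (3 equiv), THF, −20 → 0 °C
Reagents that add atoms: N,O-dimethylhydroxylamine hydrochloride CNOC.Cl
Why: Weinreb amide formation by aminolysis of the ester with the magnesium amide made in the flask; the ketal is inert to base.

Step 8
Reactants: 11 methyl 2-methyl-3-oxobutanoate; 10 N-methoxy-N-methyl-2-(2-methyl-1,3-dioxolan-2-yl)acetamide
Product: 13 methyl 2-methyl-6-(2-methyl-1,3-dioxolan-2-yl)-3,5-dioxohexanoate, via the dilithium dienolate 12 (not isolated)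
Conditions: LiN(i-Pr)2 (2.1 equiv), THF, −78 → 0 °C; then 10 (0.7 equiv), −78 → 0 °C; sat. aq. NH4Cl
Reagents that add atoms: none
Why: Acylation of a β-keto ester dianion at its terminal carbon by a Weinreb amide; the chelated tetrahedral adduct collapses only on work-up, so there should be no over-addition and no proton transfer from product to dianion.

Step 9
Reactants: 13 methyl 2-methyl-6-(2-methyl-1,3-dioxolan-2-yl)-3,5-dioxohexanoate; 8 1-[2,6-bis(benzyloxy)-3-(bromomethyl)-4-methoxy-5-methylphenyl]butan-1-one
Product: 14 methyl 4-{[2,4-bis(benzyloxy)-3-butanoyl-6-methoxy-5-methylphenyl]methyl}-2-methyl-6-(2-methyl-1,3-dioxolan-2-yl)-3,5-dioxohexanoate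
Conditions: NaH (1.0 equiv on 13, 13 in 1.2-fold excess over 8), THF, 0 °C; then 8, 0 °C → rt
Reagents that add atoms: none
Why: C-alkylation of a 1,3-diketone sodium enolate by a benzylic bromide (SN2); C4 is the only CH2 between two ketones because the ketal keeps C6 non-acidic and C2 is a less acidic β-keto ester CH, and one equivalent of mild base leaves the butanoyl ketone unenolised.

Step 10
Reactants: 14 methyl 4-{[2,4-bis(benzyloxy)-3-butanoyl-6-methoxy-5-methylphenyl]methyl}-2-methyl-6-(2-methyl-1,3-dioxolan-2-yl)-3,5-dioxohexanoate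
Product: 15 methyl 4-{[2,4-bis(benzyloxy)-3-butanoyl-6-methoxy-5-methylphenyl]methyl}-2-methyl-3,5,7-trioxooctanoate
Conditions: 2 M HCl, THF, rt; extraction at pH 5–6, crude taken on
Reagents that add atoms: water O
Why: Acid-catalysed hydrolysis of the dioxolane; benzyl ethers and the methyl ester should tolerate dilute acid at room temperature, and the triketo ester is not chromatographed.

Step 11
Reactants: 15 methyl 4-{[2,4-bis(benzyloxy)-3-butanoyl-6-methoxy-5-methylphenyl]methyl}-2-methyl-3,5,7-trioxooctanoate
Product: 17 1-{3-[(3-acetyl-2,4,6-trihydroxy-5-methylphenyl)methyl]-2,6-bis(benzyloxy)-4-methoxy-5-methylphenyl}butan-1-one, via the cyclohexanetrione 16 (not isolated)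
Conditions: Mg(OMe)2 (6 equiv), MeOH, argon, rt → 60 °C; then cold 1 M HCl
Reagents that add atoms: none
Why: Mg(OMe)2 turns the diketone and keto ester units into magnesium chelates; the C6 carbon of the C5/C7 diketonate adds to the ester carbonyl C1, methoxide leaves, and the 2-acetylcyclohexane-1,3,5-trione 16 enolises irreversibly to aromatic ring B (intramolecular Claisen or Dieckmann-type condensation, the closest known case being the magnesium methoxide cyclisation of 3,5,7-triketo esters and their pyrones to acylphloroglucinols). Ring B closes by a 6-(enolexo)-exo-trig attack that forms the C4'–C5' bond. No stereocentre is created and those at C2 and C4 of 15 are erased on aromatisation. The selectivity needed is Claisen over aldol folding: attack of C2 on the C7 ketone would give a quaternary C2 (methyl and ester) that cannot dehydrate to an arene and so reverts, and the only aromatisable aldol (C8 onto C3) needs deprotonation of the non-acidic terminal methyl, which a weak chelating base should not achieve. Lactonisation to the 4-hydroxy-2-pyrone is reversed by methoxide and feeds the same pathway, and the benzyl ethers keep the ring A oxygens from adding to the C3 and C5 ketones.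

Step 12
Reactants: 17 1-{3-[(3-acetyl-2,4,6-trihydroxy-5-methylphenyl)methyl]-2,6-bis(benzyloxy)-4-methoxy-5-methylphenyl}butan-1-one
Product: 18 1-{3-[(3-acetyl-2,4,6-trihydroxy-5-methylphenyl)methyl]-2,6-dihydroxy-4-methoxy-5-methylphenyl}butan-1-one
Conditions: H2 (1 atm), 10% Pd/C, EtOAc, rt
Reagents that add atoms: none
Why: Hydrogenolysis of aryl benzyl ethers; the hydrogen-bonded aryl ketones, the aryl methyl ether and the diarylmethane bridge should be inert under these conditions.

**Compound list**
1 | 1,3,5-trimethoxy-2-methylbenzene (2,4,6-trimethoxytoluene) | Cc1c(OC)cc(OC)cc1OC | starting material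
2 | butanoyl chloride | CCCC(=O)Cl | starting material
3 | 1-(2,4,6-trimethoxy-3-methylphenyl)butan-1-one | CCCC(=O)c1c(OC)c(C)c(OC)cc1OC | intermediate
4 | 1-(2,6-dihydroxy-4-methoxy-3-methylphenyl)butan-1-one | CCCC(=O)c1c(O)c(C)c(OC)cc1O | intermediate
5 | 3-butanoyl-2,4-dihydroxy-6-methoxy-5-methylbenzaldehyde | CCCC(=O)c1c(O)c(C)c(OC)c(C=O)c1O | intermediate
6 | 2,4-bis(benzyloxy)-3-butanoyl-6-methoxy-5-methylbenzaldehyde | CCCC(=O)c1c(OCc2ccccc2)c(C)c(OC)c(C=O)c1OCc1ccccc1 | intermediate
7 | 1-[2,6-bis(benzyloxy)-3-(hydroxymethyl)-4-methoxy-5-methylphenyl]butan-1-one | CCCC(=O)c1c(OCc2ccccc2)c(C)c(OC)c(CO)c1OCc1ccccc1 | intermediate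
8 | 1-[2,6-bis(benzyloxy)-3-(bromomethyl)-4-methoxy-5-methylphenyl]butan-1-one | CCCC(=O)c1c(OCc2ccccc2)c(C)c(OC)c(CBr)c1OCc1ccccc1 | intermediate
9 | ethyl 2-(2-methyl-1,3-dioxolan-2-yl)acetate | CCOC(=O)CC1(C)OCCO1 | starting material
10 | N-methoxy-N-methyl-2-(2-methyl-1,3-dioxolan-2-yl)acetamide | CON(C)C(=O)CC1(C)OCCO1 | intermediate
11 | methyl 2-methyl-3-oxobutanoate | COC(=O)C(C)C(C)=O | starting material
12 | dilithium dienolate of methyl 2-methyl-3-oxobutanoate (not isolated) | [Li+].[Li+].[CH2-]C([O-])=C(C)C(=O)OC | intermediate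
13 | methyl 2-methyl-6-(2-methyl-1,3-dioxolan-2-yl)-3,5-dioxohexanoate (racemic, keto–enol mixture) | COC(=O)C(C)C(=O)CC(=O)CC1(C)OCCO1 | intermediate
14 | methyl 4-{[2,4-bis(benzyloxy)-3-butanoyl-6-methoxy-5-methylphenyl]methyl}-2-methyl-6-(2-methyl-1,3-dioxolan-2-yl)-3,5-dioxohexanoate (stereoisomer and enol mixture) | COC(=O)C(C)C(=O)C(Cc1c(OC)c(C)c(OCc2ccccc2)c(C(=O)CCC)c1OCc1ccccc1)C(=O)CC1(C)OCCO1 | intermediate
15 | methyl 4-{[2,4-bis(benzyloxy)-3-butanoyl-6-methoxy-5-methylphenyl]methyl}-2-methyl-3,5,7-trioxooctanoate (stereoisomer and enol mixture) | COC(=O)C(C)C(=O)C(Cc1c(OC)c(C)c(OCc2ccccc2)c(C(=O)CCC)c1OCc1ccccc1)C(=O)CC(C)=O | intermediate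
16 | 2-acetyl-4-{[2,4-bis(benzyloxy)-3-butanoyl-6-methoxy-5-methylphenyl]methyl}-6-methylcyclohexane-1,3,5-trione (stereoisomer mixture, not isolated) | CC(=O)C1C(=O)C(C)C(=O)C(Cc2c(OC)c(C)c(OCc3ccccc3)c(C(=O)CCC)c2OCc2ccccc2)C1=O | intermediate
17 | 1-{3-[(3-acetyl-2,4,6-trihydroxy-5-methylphenyl)methyl]-2,6-bis(benzyloxy)-4-methoxy-5-methylphenyl}butan-1-one | CCCC(=O)c1c(OCc2ccccc2)c(C)c(OC)c(Cc2c(O)c(C)c(O)c(C(C)=O)c2O)c1OCc1ccccc1 | intermediate
18 | 1-{3-[(3-acetyl-2,4,6-trihydroxy-5-methylphenyl)methyl]-2,6-dihydroxy-4-methoxy-5-methylphenyl}butan-1-one (CNP0258463.0) | CCCC(=O)c1c(O)c(C)c(OC)c(Cc2c(O)c(C)c(O)c(C(C)=O)c2O)c1O | target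

**Step count**
Total steps: 12. Longest linear sequence: 10 steps (steps 1–6 and 9–12, from 2,4,6-trimethoxytoluene); the chain branch (steps 7 and 8) joins at step 9.

**Steps most likely to fail**

Step 11. Ring closure may be slow because the C4 substituent disfavours the planar magnesium chelates, and methoxide may then cleave the 2-substituted 1,3-diketone by retro-Claisen scission (loss of the acetyl end or chain fragmentation). The fallback abandons the folding and couples a preformed ring B; it sets out from alcohol 7 and returns at 17. Bought 2-methylbenzene-1,3,5-triol would be C-acetylated (Ac2O, BF3·OEt2, then aqueous work-up; Friedel–Crafts acylation) to 1-(2,4,6-trihydroxy-3-methylphenyl)ethan-1-one F1. F1 would then be benzylated at its single free ring carbon by the stabilised benzylic cation from 7 (catalytic TsOH, dioxane, rt; Friedel–Crafts benzylation), which should give 17 directly.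

Step 9. The cation-like benzylic bromide may alkylate the diketonate on oxygen instead of carbon, or ionise and lose a benzyl group through a quinone methide before it is captured. The fallback forms the bridge bond by a carbon-only dianion alkylation; it sets out from 8 and 11 and returns at 14. The dienolate 12 (from 11, LiN(i-Pr)2, THF, −78 °C) would be alkylated at its terminal carbon by 8 to give methyl 5-[2,4-bis(benzyloxy)-3-butanoyl-6-methoxy-5-methylphenyl]-2-methyl-3-oxopentanoate F2. F2 would be deprotonated again (LiN(i-Pr)2, 3.2 equiv, the third equivalent holding the butanoyl ketone as its enolate) and acylated at C4 by Weinreb amide 10 to give 14.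

Step 10. During acid unmasking the free triketo ester may lactonise or undergo aldol condensation, or lose ring A by acid-induced retro-Michael cleavage, and it cannot be purified easily. The fallback carries the chain as a robust pyrone; it sets out from 14 and returns at 17. Compound 14 would be lactonised (DBU, toluene, 80 °C) to 5-{[2,4-bis(benzyloxy)-3-butanoyl-6-methoxy-5-methylphenyl]methyl}-4-hydroxy-3-methyl-6-[(2-methyl-1,3-dioxolan-2-yl)methyl]-2H-pyran-2-one F3. Hydrolysis of the ketal (2 M HCl, THF) would give 5-{[2,4-bis(benzyloxy)-3-butanoyl-6-methoxy-5-methylphenyl]methyl}-4-hydroxy-3-methyl-6-(2-oxopropyl)-2H-pyran-2-one F4. Mg(OMe)2 in MeOH would open the lactone of F4 to 15 in the flask and close ring B to 17.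

**Further compounds**
F1 | step 11 | 1-(2,4,6-trihydroxy-3-methylphenyl)ethan-1-one | CC(=O)c1c(O)cc(O)c(C)c1O
F2 | step 9 | methyl 5-[2,4-bis(benzyloxy)-3-butanoyl-6-methoxy-5-methylphenyl]-2-methyl-3-oxopentanoate | COC(=O)C(C)C(=O)CCc1c(OC)c(C)c(OCc2ccccc2)c(C(=O)CCC)c1OCc1ccccc1
F3 | step 10 | 5-{[2,4-bis(benzyloxy)-3-butanoyl-6-methoxy-5-methylphenyl]methyl}-4-hydroxy-3-methyl-6-[(2-methyl-1,3-dioxolan-2-yl)methyl]-2H-pyran-2-one | CC1(CC2=C(Cc3c(OC)c(C)c(OCc4ccccc4)c(C(=O)CCC)c3OCc3ccccc3)C(O)=C(C)C(=O)O2)OCCO1
F4 | step 10 | 5-{[2,4-bis(benzyloxy)-3-butanoyl-6-methoxy-5-methylphenyl]methyl}-4-hydroxy-3-methyl-6-(2-oxopropyl)-2H-pyran-2-one | CC(=O)CC1=C(Cc2c(OC)c(C)c(OCc3ccccc3)c(C(=O)CCC)c2OCc2ccccc2)C(O)=C(C)C(=O)O1
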